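**Retrosynthetic overview**
- Gentiside G is cut first at the ester bond between O1 and the acyl carbon. This gives (S)-17-methylnonadecan-1-ol and benzyl-protected 2,3-dihydroxybenzoic acid, and the catechol is freed last by hydrogenolysis.
- The plan rests on the run of sixteen plain CH2 groups, C1 to C16, between O1 and the only stereocentre, C17. Any CH2–CH2 bond in this run can be made from two primary radicals, and C14–C15 is chosen.
- That bond comes from a crossed Kolbe electrolysis of (S)-4-methylhexanoic acid (C15–C19 plus the methyl branch) with 15-acetoxypentadecanoic acid (O1, C1–C14). Each acid loses its carboxyl carbon as CO2.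
- C17 is bought with (S)-2-methylbutan-1-ol and extended by two carbons through a malonic ester synthesis. The C1–C14 piece comes from 15-pentadecanolide.
- No ring is formed anywhere. The benzene ring of the catechol ester is bought, and the macrolactone ring of the C15 building block is only opened.

Key step: step 6

Assumption: the chain is numbered from the carbinol carbon C1 (bound to ester oxygen O1) to the terminal methyl C19. The optical purity of commercial (S)-2-methylbutan-1-ol, which no later step raises or lowers, is taken to set that of the target.

Step 1
Reactants: 1 (S)-2-methylbutan-1-ol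
Product: 2 (S)-2-methylbutyl 4-methylbenzenesulfonate
Conditions: TsCl, Et3N, DMAP (cat.), CH2Cl2, 0 °C to rt
Reagents that add atoms: 4-toluenesulfonyl chloride (TsCl), Cc1ccc(cc1)S(=O)(=O)Cl
Why: Sulfonylation of a primary alcohol at oxygen (tosylate formation) breaks no bond at the stereocentre, so the S configuration of the future C17 is carried over unchanged.

Step 2
Reactants: 2 (S)-2-methylbutyl 4-methylbenzenesulfonate; 3 diethyl malonate
Product: 5 diethyl 2-[(2S)-2-methylbutyl]malonate, via sodium enolate of diethyl malonate 4 (not isolated)
Conditions: 3 (1.3 equiv), NaOEt (1.1 equiv), EtOH, rt; then 2, reflux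
Reagents that add atoms: none
Why: Malonic ester synthesis: ethoxide deprotonates 3 to the soft enolate 4, which displaces the primary tosylate by SN2 (a slight excess of 3 holds back double alkylation), and the stereocentre, one carbon away from the reacting CH2, takes no part and stays S.

Step 3
Reactants: 5 diethyl 2-[(2S)-2-methylbutyl]malonate
Product: 7 (S)-4-methylhexanoic acid, via 2-[(2S)-2-methylbutyl]malonic acid 6 (not isolated)
Conditions: KOH, EtOH/H2O, reflux, EtOH distilled off; then aq. H2SO4, reflux; distillation
Reagents that add atoms: potassium hydroxide, [K+].[OH-]
Why: Saponification and then decarboxylation of the free malonic acid 6 through its cyclic six-membered transition state close the malonic ester synthesis in one pot, and the stereocentre, γ to the remaining carboxyl group and without an acidic hydrogen, cannot epimerise in base or acid.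

Step 4
Reactants: 8 15-pentadecanolide
Product: 9 15-hydroxypentadecanoic acid
Conditions: KOH, MeOH/H2O, reflux; then aq. HCl, 0 °C
Reagents that add atoms: potassium hydroxide, [K+].[OH-]
Why: Saponification of the lactone is driven to completion by carboxylate formation, and the hydroxy acid set free on cold acidification has no tendency to close the sixteen-membered ring again.

Step 5
Reactants: 9 15-hydroxypentadecanoic acid
Product: 10 15-acetoxypentadecanoic acid
Conditions: Ac2O (excess), pyridine, DMAP (cat.), rt; then H2O, acidic work-up
Reagents that add atoms: acetic anhydride, CC(=O)OC(C)=O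
Why: DMAP-catalysed O-acetylation of a primary alcohol with excess anhydride is fast, the aqueous quench returns any carboxyl group activated in passing to the free acid, and the acetate shields the hydroxyl from anodic oxidation and from acylation during step 6.

Step 6
Reactants: 7 (S)-4-methylhexanoic acid; 10 15-acetoxypentadecanoic acid
Product: 13 (S)-17-methylnonadecyl acetate, via 3-methylpentyl radical 11 (not isolated), via 14-acetoxytetradecyl radical 12 (not isolated)
Conditions: 7 (5 equiv), 10 (1 equiv), NaOMe (5 mol% of total acid), MeOH, undivided cell, smooth Pt anode, Pt cathode, constant current ca. 0.25 A cm−2, 40–45 °C, polarity reversed at intervals, stopped when the bath turns faintly alkaline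
Reagents that add atoms: none
Why: In the weakly acidic, partly neutralised methanol the carboxylates of 7 and 10 sit on the smooth Pt anode and each gives up one electron at high current density; the acyloxy radicals shed CO2 at once, and the primary radicals 11 and 12, formed side by side in high local concentration, combine to make the C14–C15 bond while the cathode discharges protons to H2. This is a crossed (mixed) Kolbe electrolysis, the long-established anodic decarboxylative coupling by which a short branched acid is grafted onto a long ω-functionalised fatty acid. No ring is closed and no stereocentre is made: C17 arrives with 7 and sits two carbons from the radical centre C15, a 1,3-hydrogen shift being geometrically out of reach, so its S configuration should be kept in all of the 13 that forms. The selectivity needed is hetero- over homocoupling, which is purely statistical; it is secured by the fivefold excess of the cheap acid 7, so that most of radical 12 should meet 11, and by the wide gap in properties between 13 and the two symmetrical dimers (a C12 hydrocarbon that leaves under vacuum or with the first hexane fraction, and a far more polar, sparingly soluble C28 diacetate). Over-oxidation to carbocations (the Hofer–Moest path) should stay minor because both radicals are primary and carry no α-substituent, and Pt, methanol, a low degree of neutralisation and high current density all favour the radical path. The acetate is inert at the anode, and any methanolysis as the bath turns alkaline is harmless because step 7 removes this group anyway.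

Step 7
Reactants: 13 (S)-17-methylnonadecyl acetate
Product: 14 (S)-17-methylnonadecan-1-ol
Conditions: K2CO3 (0.2 equiv), MeOH/THF, rt
Reagents that add atoms: none
Why: Carbonate-catalysed transesterification (methanolysis) of a primary acetate is mild and complete in excess methanol, THF keeps the waxy substrate in solution, and the saturated chain with C17 offers nothing else to react.

Step 8
Reactants: 15 2,3-dihydroxybenzoic acid
Product: 16 benzyl 2,3-bis(benzyloxy)benzoate
Conditions: BnBr (3.5 equiv), K2CO3, DMF, 60 °C
Reagents that add atoms: benzyl bromide, BrCc1ccccc1
Why: Williamson etherification of both phenols and SN2 alkylation of the carboxylate run together with the very reactive benzyl bromide, so exhaustive benzylation sidesteps any need to tell the three acidic groups apart.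

Step 9
Reactants: 16 benzyl 2,3-bis(benzyloxy)benzoate
Product: 17 2,3-bis(benzyloxy)benzoic acid
Conditions: KOH, MeOH/THF/H2O, reflux; then aq. HCl
Reagents that add atoms: potassium hydroxide, [K+].[OH-]
Why: Saponification cleaves the benzyl ester by acyl–oxygen fission while the two aryl benzyl ethers are inert to hydroxide.

Step 10
Reactants: 14 (S)-17-methylnonadecan-1-ol; 17 2,3-bis(benzyloxy)benzoic acid
Product: 18 (S)-17-methylnonadecyl 2,3-bis(benzyloxy)benzoate
Conditions: DCC, DMAP (cat.), CH2Cl2, 0 °C to rt
Reagents that add atoms: none
Why: Steglich esterification: DCC activates 17, DMAP relays the acyl group as an acylpyridinium ion to the unhindered primary alcohol 14, the benzyl ethers keep the catechol oxygens from competing, and C17 is sixteen carbons away from the reaction site.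

Step 11
Reactants: 18 (S)-17-methylnonadecyl 2,3-bis(benzyloxy)benzoate
Product: 19 gentiside G, (S)-17-methylnonadecyl 2,3-dihydroxybenzoate
Conditions: H2 (1 atm), 10% Pd/C, EtOAc/EtOH, rt
Reagents that add atoms: none
Why: Catalytic hydrogenolysis cleaves only the two benzylic C–O bonds, since the ester C1–O1 bond is not benzylic and the benzoate ring is not reduced at 1 atm, and the neutral medium spares the ester and the oxidation-prone catechol.

**Compound list**
1 | (S)-2-methylbutan-1-ol | CC[C@H](C)CO | starting material
2 | (S)-2-methylbutyl 4-methylbenzenesulfonate | CC[C@H](C)COS(=O)(=O)c1ccc(C)cc1 | intermediate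
3 | diethyl malonate | CCOC(=O)CC(=O)OCC | starting material
4 | sodium enolate of diethyl malonate (not isolated) | [Na+].CCOC(=O)[CH-]C(=O)OCC | intermediate
5 | diethyl 2-[(2S)-2-methylbutyl]malonate | CC[C@H](C)CC(C(=O)OCC)C(=O)OCC | intermediate
6 | 2-[(2S)-2-methylbutyl]malonic acid (not isolated) | CC[C@H](C)CC(C(=O)O)C(=O)O | intermediate
7 | (S)-4-methylhexanoic acid | CC[C@H](C)CCC(=O)O | intermediate
8 | 15-pentadecanolide (oxacyclohexadecan-2-one) | O=C1CCCCCCCCCCCCCCO1 | starting material
9 | 15-hydroxypentadecanoic acid | OCCCCCCCCCCCCCCC(=O)O | intermediate
10 | 15-acetoxypentadecanoic acid | CC(=O)OCCCCCCCCCCCCCCC(=O)O | intermediate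
11 | 3-methylpentyl radical from 7, radical centre at the future C15, groups at the future C17 arranged in space as in 7 (not isolated) | CC[C@H](C)C[CH2] | intermediate
12 | 14-acetoxytetradecyl radical from 10, radical centre at the future C14 (not isolated) | CC(=O)OCCCCCCCCCCCCC[CH2] | intermediate
13 | (S)-17-methylnonadecyl acetate | CC[C@H](C)CCCCCCCCCCCCCCCCOC(C)=O | intermediate
14 | (S)-17-methylnonadecan-1-ol | CC[C@H](C)CCCCCCCCCCCCCCCCO | intermediate
15 | 2,3-dihydroxybenzoic acid | OC(=O)c1cccc(O)c1O | starting material
16 | benzyl 2,3-bis(benzyloxy)benzoate | O=C(OCc1ccccc1)c2cccc(OCc3ccccc3)c2OCc4ccccc4 | intermediate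
17 | 2,3-bis(benzyloxy)benzoic acid | OC(=O)c1cccc(OCc2ccccc2)c1OCc3ccccc3 | intermediate
18 | (S)-17-methylnonadecyl 2,3-bis(benzyloxy)benzoate | CC[C@H](C)CCCCCCCCCCCCCCCCOC(=O)c1cccc(OCc2ccccc2)c1OCc3ccccc3 | intermediate
19 | gentiside G, (S)-17-methylnonadecyl 2,3-dihydroxybenzoate | CC[C@H](C)CCCCCCCCCCCCCCCCOC(=O)c1cccc(O)c1O | target

**Total step count:** 11
**Longest linear sequence:** 7 steps (1, 2, 3, 6, 7, 10, 11)

**Steps most likely to fail**

**Risk 1, step 6 (crossed Kolbe electrolysis).**
- What may go wrong:
  - Homocoupling and disproportionation of the radicals may consume the long-chain partner and burden the purification.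
  - Over-oxidation to cations may compete.
  - Waxy deposits may foul the anode until the current efficiency collapses.
- The fallback sets out from 8 and 2 and comes back at 14. It makes the neighbouring CH2–CH2 bond (C15–C16) by a polar, copper-catalysed Grignard–tosylate cross-coupling instead of a radical coupling.
- Lactone 8 is reduced with LiAlH4 in THF to pentadecane-1,15-diol F1.
- Monobromination with 48% aq. HBr in refluxing toluene gives 15-bromopentadecan-1-ol F2.
- 3,4-Dihydro-2H-pyran and pyridinium tosylate (cat.) in CH2Cl2 give 2-[(15-bromopentadecyl)oxy]oxane F3, a mixture at the acetal carbon.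
- Mg in THF converts this into [15-(oxan-2-yloxy)pentadecyl]magnesium bromide F4.
- Coupling of F4 with tosylate 2 under Li2CuCl4 catalysis (THF, −20 °C to rt) gives 2-{[(17S)-17-methylnonadecyl]oxy}oxane F5.
- TsOH (cat.) in MeOH then frees 14. The stereocentre of 2 is again only a neighbour of the reacting carbon.

**Risk 2, step 2 (malonate alkylation).**
- What may go wrong: SN2 displacement at the β-branched carbon may be sluggish, so that substitution by ethoxide, elimination and double alkylation compete.
- The fallback sets out from 2 and comes back at 7. It reverses the polarity of that carbon.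
- LiBr in refluxing acetone turns 2 into (S)-1-bromo-2-methylbutane F6.
- Mg in THF gives (S)-2-methylbutylmagnesium bromide F7.
- F7 opens oxirane (Li2CuCl4 cat., THF, −30 to 0 °C, dilute HCl quench) to give (S)-4-methylhexan-1-ol F8.
- TEMPO (cat.) with PhI(OAc)2 in MeCN/H2O oxidises the primary alcohol to 7. The stereocentre is never at or next to an acidic position.

**Risk 3, step 10 (Steglich esterification).**
- What may go wrong:
  - The carbodiimide-activated acid may rearrange to an unreactive N-acylurea faster than the acyl group is transferred, because of the ortho-benzyloxy group.
  - The urea may be hard to remove from a waxy ester.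
- The fallback sets out from 14 and 17 and comes back at 18. It forms the ester by making the C1–O1 bond rather than the acyl–O1 bond.
- MsCl and Et3N in CH2Cl2 at 0 °C convert 14 into (S)-17-methylnonadecyl methanesulfonate F9.
- The cesium carboxylate of 17 (Cs2CO3, DMF, 60 °C) displaces the mesylate by SN2 to give 18.

**Further compounds**
F1 | step 6 | pentadecane-1,15-diol | OCCCCCCCCCCCCCCCO
F2 | step 6 | 15-bromopentadecan-1-ol | OCCCCCCCCCCCCCCCBr
F3 | step 6 | 2-[(15-bromopentadecyl)oxy]oxane | BrCCCCCCCCCCCCCCCOC1CCCCO1
F4 | step 6 | [15-(oxan-2-yloxy)pentadecyl]magnesium bromide | Br[Mg]CCCCCCCCCCCCCCCOC1CCCCO1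
F5 | step 6 | 2-{[(17S)-17-methylnonadecyl]oxy}oxane | CC[C@H](C)CCCCCCCCCCCCCCCCOC1CCCCO1
F6 | step 2 | (S)-1-bromo-2-methylbutane | CC[C@H](C)CBr
F7 | step 2 | (S)-2-methylbutylmagnesium bromide | CC[C@H](C)C[Mg]Br
F8 | step 2 | (S)-4-methylhexan-1-ol | CC[C@H](C)CCCO
F9 | step 10 | (S)-17-methylnonadecyl methanesulfonate | CC[C@H](C)CCCCCCCCCCCCCCCCOS(C)(=O)=O
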